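| flask | starting material | partner | remark | time |
|---|---|---|---|---|
| blue | 0.25 M | 0.60 M | run made earlier |  |
| ochre | 1 M | 0.60 M | run made earlier |  |
| amber | 0.50 M | 1.2 M | run made earlier |  |
| flask | 0.50 M | 0.600 M |  | 6.0 d |

- blue (time / d: target / %, side product / %): 0.417: 22.0, 68.2; 0.625: 24.1, 70.5; 0.833: 24.5, 71.4; 1.25: 24.5, 73.5; 2.08: 24.1, 73.4; 3.00: 25.6, 74.1; 5.00: 25.2, 74.5
- ochre (time / d: target / %, side product / %): 0.417: 10.1, 47.1; 0.625: 9.9, 48.2; 0.833: 10.0, 47.5; 1.25: 9.7, 47.7; 2.08: 9.3, 46.0; 3.00: 9.8, 46.7; 5.00: 9.7, 46.3
- amber (time / d: target / %, side product / %): 1.04: 23.8, 74.4; 2.08: 24.2, 74.9; 3.00: 23.1, 74.9; 4.00: 24.0, 75.5; 5.00: 24.2, 75.6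

(each reading ± 0.5 percentage points)

1. at 6.0 d, what has stopped the reaction, if anything has (all of the starting material has reacted / forward and back rates have come level / it is still moving)
2. target at 6.0 d, in percent of the starting material charged
3. side product at 6.0 d, in percent of the starting material charged

- the analysis behind the earlier runs scatters by 0.5 percentage points, standard deviation
- the reaction counts as stopped when no species that holds the starting material changes by six tenths of a point or more over the second half of the time

The ochre run is flat from its first reading: target plus side product stand at 56.0 % of its charge at its last. So read partner as the limiting reagent in ochre, and define the partner yield Y, product made per partner charged: the ochre readings give 0.933.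

But do not carry Y as a constant. Call L the share of partner lost, what Y lacks of a whole. Assume L = b·D/Ā, with D the partner charge and Ā the mean starting material during the reaction. Ochre's Ā is 0.720 M, so the ochre readings put the loss constant b at 0.0800.

Now go round on the flask. Suppose its whole charge of starting material reacts: Ā = 0.250 M, L = 0.192, and partner covers 0.485 M. Put that back: Ā = 0.258 M, L = 0.186, and partner covers 0.488 M, less than the 0.50 M charged. My estimate of target plus side product is therefore 97.6 % of the starting material charged, unsplit.

The forecast's end is: all of the starting material has reacted. It gives target 21 % (18 % to 24 %) and side product 78.5 % (73 % to 82 %): “I expect full consumption”. Its sum of 99.5 % stands above my estimate.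

The flask's end is: all of the starting material has reacted. It gives target 21.0 % and side product 68.3 %. At 6.00 d open intermediate holds 9.16 %, starting material 0.925 % and dormant form 0.555 %, with partner at 0 %. So L in this flask is 0.255, more than the 0.186 from b.

    starting material + second intermediate → side product (k = 0.00460 /M/s)
    2 second intermediate → homo product (k = 1.50 × 10⁻⁴ /M/s)
    starting material ⇌ open intermediate (K = 9.90, k = 4.50 × 10⁻⁴ /s)
    open intermediate + second intermediate → target (k = 1.70 × 10⁻⁴ /M/s)
    starting material ⇌ dormant form (K = 0.600, k = 5.80 × 10⁻⁵ /s)
    partner → second intermediate (k = 3.00 × 10⁻⁴ /s)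

Try the neighbour with 0.15 M of partner. There b gives L = 0.0279, so partner covers 0.146 M, or 29.2 % of the starting material charged. Computed, that neighbour holds 29.4 % as target plus side product, with partner at 0 %.

The readings were computed on assumed constants; the scatter is artificial.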